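The saturated Ca–Cb bridge between C5 of ring A (benzo ring of the chromene) and ring B (hydroxyphenyl ring) is read as a masked vinyl group, and C5 as a former phenol oxygen. One palladium-catalysed three-component coupling makes C5–Ca and Cb–ring B together: a ring B aryl(vinyl)boronate undergoes a metal-induced 1,2-shift while ring A enters as its C5 triflate. That triflate is a 2,2-dimethylchroman-4-one already bearing the C7 prenyl ether. It comes from symmetric phloroglucinol, where chelation to the C4 carbonyl distinguishes the C5 and C7 oxygens. Ring B carries a fluoride-stable tetrahydropyranyl acetal, so the later C–B protonolysis never has to occur beside a phenoxide.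

Key step: step 4

Numbering: chromene numbering O1, C2, C3, C4, C4a, C5 to C8, C8a; Ca is the bridge carbon on C5, Cb the bridge carbon on ring B.

Assumption: the bromoaryl tetrahydropyranyl ether is bought as the racemate; its acetal carbon, the boron-bearing Cb and the C4 carbinol are all uncontrolled, so the intermediates that hold them are carried on as diastereomer mixtures, which is harmless because the target is achiral.

Step 1
Reactants: 1 phloroglucinol; 2 3-methylbut-2-enoic acid
Product: 3 5,7-dihydroxy-2,2-dimethylchroman-4-one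
Conditions: P2O5/MeSO3H (1:10 w/w), 70 °C
Reagents that add atoms: none
Why: Friedel–Crafts acylation of the threefold-symmetric arene by activated 2 followed by intramolecular oxa-Michael closure is a well-used chromanone synthesis, in which symmetry allows only one ring-fusion isomer and the deactivating acyl group discourages a second annulation.

Step 2
Reactants: 3 5,7-dihydroxy-2,2-dimethylchroman-4-one; 4 1-bromo-3-methylbut-2-ene (prenyl bromide)
Product: 5 5-hydroxy-2,2-dimethyl-7-(3-methylbut-2-enyloxy)chroman-4-one
Conditions: K2CO3 (1.1 equiv), 4 (1.05 equiv), acetone, 55 °C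
Reagents that add atoms: none
Why: Williamson etherification, in which the C5 hydroxyl is held in a hydrogen bond to the C4 carbonyl and is less acidic and less nucleophilic, so one equivalent of weak base and of 4 should alkylate the free C7 hydroxyl selectively.

Step 3
Reactants: 5 5-hydroxy-2,2-dimethyl-7-(3-methylbut-2-enyloxy)chroman-4-one
Product: 6 2,2-dimethyl-7-(3-methylbut-2-enyloxy)-4-oxochroman-5-yl trifluoromethanesulfonate
Conditions: Tf2O (1.2 equiv), pyridine (3 equiv), CH2Cl2, 0 °C
Reagents that add atoms: trifluoromethanesulfonic anhydride, O=S(=O)(OS(=O)(=O)C(F)(F)F)C(F)(F)F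
Why: O-sulfonylation of a phenol, in which the strongly electrophilic anhydride overcomes the chelation of the only remaining hydroxyl and excess pyridine keeps the medium non-acidic so that the prenyl ether survives.

Step 4
Reactants: 7 2-(4-bromophenoxy)tetrahydro-2H-pyran (racemic); 8 vinylboronic pinacol ester; 6 2,2-dimethyl-7-(3-methylbut-2-enyloxy)-4-oxochroman-5-yl trifluoromethanesulfonate
Product: 11 2,2-dimethyl-7-(3-methylbut-2-enyloxy)-5-{2-(4,4,5,5-tetramethyl-1,3,2-dioxaborolan-2-yl)-2-[4-(tetrahydro-2H-pyran-2-yloxy)phenyl]ethyl}chroman-4-one (racemic at Cb; acetal diastereomers), via ring B aryllithium 9 (not isolated), via lithium aryl(vinyl)boronate 10 (not isolated)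
Conditions: 7 (1.3 equiv), t-BuLi (2.6 equiv), Et2O, −78 °C; 8 (1.4 equiv), −78 °C to rt; solvent exchange to THF; 6 (1 equiv), Pd(OAc)2 (5 mol %), 1,1'-bis(dicyclohexylphosphino)ferrocene (6 mol %), KOTf (2 equiv), THF, 60 °C
Reagents that add atoms: none
Why: Zerovalent palladium generated in situ inserts into the C5–O(triflate) bond of 6, which the ortho C4 carbonyl renders electron-poor while both ring A oxygens sit meta, and since triflate does not bind the metal a cationic bisphosphine arylpalladium results whose open site takes up the vinyl group of 10. Coordination triggers a 1,2-metallate shift in which the ring B aryl moves from boron to the boron-bearing carbon (Cb) while palladium bonds to the terminal carbon (Ca), and reductive elimination then joins Ca to C5 and returns zerovalent palladium. This is the known palladium-catalysed conjunctive cross-coupling of aryl(vinyl)boron ate complexes with aryl triflates, and it closes no ring. The single new stereocentre, the boron-bearing Cb, has no controlling element because the ligand is achiral and the acetal centre is remote, so it forms racemic and is erased in step 7. The selectivity required is metallate shift over direct aryl or vinyl transmetalation and over beta-hydride loss from the alkylpalladium; the triflate leaving group together with KOTf, which precipitates the bromide left by the lithiation, keeps palladium cationic, and the wide-bite-angle ferrocenyl bisphosphine hastens reductive elimination. A slight excess of 8 over 9 leaves no free aryllithium for the C4 ketone, the tetracoordinate boronate is too weak a nucleophile for that vinylogous-ester carbonyl, and the trisubstituted prenyl alkene binds palladium far less well than the anionic vinylboronate.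

Step 5
Reactants: 11 the chroman-4-one boronic ester
Product: 12 2,2-dimethyl-7-(3-methylbut-2-enyloxy)-5-{2-(4,4,5,5-tetramethyl-1,3,2-dioxaborolan-2-yl)-2-[4-(tetrahydro-2H-pyran-2-yloxy)phenyl]ethyl}chroman-4-ol (diastereomer mixture)
Conditions: NaBH4 (3 equiv), THF/MeOH 1:1, 0 °C to rt
Reagents that add atoms: none
Why: Borohydride 1,2-reduction of an aryl ketone, to which the pinacol boronic ester, the acetal, the aryl ethers and the isolated alkene are inert; the new C4 carbinol centre forms without control and is erased in step 6.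

Step 6
Reactants: 12 the chroman-4-ol boronic ester
Product: 14 2-{2-[2,2-dimethyl-7-(3-methylbut-2-enyloxy)-2H-chromen-5-yl]-1-[4-(tetrahydro-2H-pyran-2-yloxy)phenyl]ethyl}-4,4,5,5-tetramethyl-1,3,2-dioxaborolane (racemic at Cb; acetal diastereomers), via C4 mesylate 13 (not isolated)
Conditions: MsCl (1.5 equiv), Et3N (5 equiv), CH2Cl2, 0 °C to rt
Reagents that add atoms: none
Why: Dehydration through a sulfonate ester (mesylation, then E1/E2 loss of methanesulfonate), in which the C4 mesylate is activated by O1 (ortho) and the C7 oxygen (para) and should leave at or below room temperature while the amine removes a C3 proton, all under basic buffering that spares the acid-labile prenyl ether and acetal.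

Step 7
Reactants: 14 the chromene boronic ester
Product: 15 2-(4-{2-[2,2-dimethyl-7-(3-methylbut-2-enyloxy)-2H-chromen-5-yl]ethyl}phenoxy)tetrahydro-2H-pyran (racemic)
Conditions: Bu4NF·3H2O (3 equiv), degassed THF, 60 °C
Reagents that add atoms: none
Why: Fluoride-mediated protodeboronation of a benzylic boronic ester, in which fluoride forms the tetracoordinate boronate and the hydrate water protonates its benzylic C–B bond; because the ring B oxygen stays capped as an acetal (a silyl ether would fall first and leave a phenoxide) the ring is only anisole-like, and the Cb stereocentre disappears here.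

Step 8
Reactants: 15 the tetrahydropyranyl ether of the target
Product: 16 4-{2-[2,2-dimethyl-7-(3-methylbut-2-enyloxy)-2H-chromen-5-yl]ethyl}phenol (CNP0337021.0, achiral)
Conditions: pyridinium p-toluenesulfonate (10 mol %), MeOH/THF, rt to 40 °C
Reagents that add atoms: none
Why: Acid-catalysed acetal exchange (tetrahydropyranyl ether cleavage), which is easy for an aryl acetal because phenol is a good leaving group, so a buffered pyridinium acid in methanol should suffice and is too weak to protonate the chromene or ionise the prenyl ether.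

Compound list
1 | phloroglucinol | Oc1cc(O)cc(O)c1 | starting material
2 | 3-methylbut-2-enoic acid | CC(C)=CC(=O)O | starting material
3 | 5,7-dihydroxy-2,2-dimethylchroman-4-one | CC1(C)CC(=O)c2c(O)cc(O)cc2O1 | intermediate
4 | 1-bromo-3-methylbut-2-ene | CC(C)=CCBr | starting material
5 | 5-hydroxy-2,2-dimethyl-7-(3-methylbut-2-enyloxy)chroman-4-one | CC(C)=CCOc1cc(O)c2c(c1)OC(C)(C)CC2=O | intermediate
6 | 2,2-dimethyl-7-(3-methylbut-2-enyloxy)-4-oxochroman-5-yl trifluoromethanesulfonate | CC(C)=CCOc1cc(OS(=O)(=O)C(F)(F)F)c2c(c1)OC(C)(C)CC2=O | intermediate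
7 | 2-(4-bromophenoxy)tetrahydro-2H-pyran (racemic) | Brc1ccc(OC2CCCCO2)cc1 | starting material
8 | vinylboronic pinacol ester | C=CB1OC(C)(C)C(C)(C)O1 | starting material
9 | 4-(tetrahydro-2H-pyran-2-yloxy)phenyllithium | [Li]c1ccc(OC2CCCCO2)cc1 | intermediate
10 | lithium [4-(tetrahydro-2H-pyran-2-yloxy)phenyl](vinyl)(pinacolato)borate | [Li+].C=C[B-]1(c2ccc(OC3CCCCO3)cc2)OC(C)(C)C(C)(C)O1 | intermediate
11 | 2,2-dimethyl-7-(3-methylbut-2-enyloxy)-5-{2-(4,4,5,5-tetramethyl-1,3,2-dioxaborolan-2-yl)-2-[4-(tetrahydro-2H-pyran-2-yloxy)phenyl]ethyl}chroman-4-one (racemic at Cb, acetal diastereomers) | CC(C)=CCOc1cc(CC(B2OC(C)(C)C(C)(C)O2)c2ccc(OC3CCCCO3)cc2)c2c(c1)OC(C)(C)CC2=O | intermediate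
12 | corresponding chroman-4-ol (diastereomer mixture) | CC(C)=CCOc1cc(CC(B2OC(C)(C)C(C)(C)O2)c2ccc(OC3CCCCO3)cc2)c2c(c1)OC(C)(C)CC2O | intermediate
13 | corresponding chroman-4-yl methanesulfonate (diastereomer mixture) | CC(C)=CCOc1cc(CC(B2OC(C)(C)C(C)(C)O2)c2ccc(OC3CCCCO3)cc2)c2c(c1)OC(C)(C)CC2OS(C)(=O)=O | intermediate
14 | 2-{2-[2,2-dimethyl-7-(3-methylbut-2-enyloxy)-2H-chromen-5-yl]-1-[4-(tetrahydro-2H-pyran-2-yloxy)phenyl]ethyl}-4,4,5,5-tetramethyl-1,3,2-dioxaborolane (racemic at Cb, acetal diastereomers) | CC(C)=CCOc1cc(CC(B2OC(C)(C)C(C)(C)O2)c2ccc(OC3CCCCO3)cc2)c2c(c1)OC(C)(C)C=C2 | intermediate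
15 | 2-(4-{2-[2,2-dimethyl-7-(3-methylbut-2-enyloxy)-2H-chromen-5-yl]ethyl}phenoxy)tetrahydro-2H-pyran (racemic) | CC(C)=CCOc1cc(CCc2ccc(OC3CCCCO3)cc2)c2c(c1)OC(C)(C)C=C2 | intermediate
16 | 4-{2-[2,2-dimethyl-7-(3-methylbut-2-enyloxy)-2H-chromen-5-yl]ethyl}phenol (CNP0337021.0) | CC(C)=CCOc1cc(CCc2ccc(O)cc2)c2c(c1)OC(C)(C)C=C2 | target

Total step count: 8. Longest linear sequence: 8 steps (steps 1 to 8; compounds 7 and 8 are bought and enter at step 4).

Steps most likely to fail

Risk 1, step 4. Four things may go wrong:
- Direct transfer of the aryl or vinyl group from boron to palladium may outrun the metallate shift.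
- Residual bromide or chelation by the C4 carbonyl may block the alkene-binding site.
- The alkylpalladium may lose a beta-hydride.
- Zerovalent palladium may slowly ionise the prenyl ether once the triflate is consumed.

The fallback replaces the three-component coupling with a two-component sp3–sp2 Suzuki–Miyaura coupling. It sets out from 6, 7 and 8 and comes back at 15. Compounds 7 and 8 are joined by an ordinary Suzuki–Miyaura vinylation (PdCl2(dppf), dppf = 1,1'-bis(diphenylphosphino)ferrocene, K2CO3, dioxane/H2O, 80 °C) to 2-(4-vinylphenoxy)tetrahydro-2H-pyran F1. Anti-Markovnikov hydroboration with 9-borabicyclo[3.3.1]nonane (THF, rt, styrene in slight excess) gives 9-{2-[4-(tetrahydro-2H-pyran-2-yloxy)phenyl]ethyl}-9-borabicyclo[3.3.1]nonane F2. This is coupled in the same flask with 6 (PdCl2(dppf), K3PO4, THF/DMF, 60 °C) to the boron-free 2,2-dimethyl-7-(3-methylbut-2-enyloxy)-5-{2-[4-(tetrahydro-2H-pyran-2-yloxy)phenyl]ethyl}chroman-4-one F3. NaBH4 reduction gives the corresponding chroman-4-ol F4, and MsCl/Et3N dehydration through its C4 methanesulfonate F5 delivers 15, so no protodeboronation is needed.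

Risk 2, step 7. The alkoxy-substituted ring B lends little stabilisation to negative charge building at Cb, so C–B cleavage may stall. Adventitious oxygen may also oxidise the boronate.

The fallback replaces heterolytic protonolysis with oxidation and radical deoxygenation. It sets out from 14 and comes back at 15. NaBO3·4H2O (THF/H2O, rt) converts the C–B bond into 2-[2,2-dimethyl-7-(3-methylbut-2-enyloxy)-2H-chromen-5-yl]-1-[4-(tetrahydro-2H-pyran-2-yloxy)phenyl]ethanol F6. NaH, CS2 and MeI (THF, 0 °C) give its O-alkyl S-methyl dithiocarbonate F7. A Barton–McCombie reduction run cold to avoid thermal elimination (Bu3SnH, Et3B/air, toluene, rt) gives 15.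

Risk 3, step 6. The C4 cation may be captured by chloride or by a second chromene molecule instead of losing a proton. Mesylation next to the peri substituent may also remain incomplete.

The fallback avoids both carbinol and cation by reducing an enol triflate. It sets out from 11, bypasses step 5 and comes back at 14. LiN(SiMe3)2 then PhNTf2 (THF, −78 °C, kept cold to forestall ring opening of the enolate) gives 2,2-dimethyl-7-(3-methylbut-2-enyloxy)-5-{2-(4,4,5,5-tetramethyl-1,3,2-dioxaborolan-2-yl)-2-[4-(tetrahydro-2H-pyran-2-yloxy)phenyl]ethyl}-2H-chromen-4-yl trifluoromethanesulfonate F8. Palladium-catalysed formate reduction (Pd(OAc)2, PPh3, HCO2H, Bu3N, DMF, 50 °C) then gives 14.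

Further compounds
F1 | step 4 | 2-(4-vinylphenoxy)tetrahydro-2H-pyran | C=Cc1ccc(OC2CCCCO2)cc1
F2 | step 4 | 9-{2-[4-(tetrahydro-2H-pyran-2-yloxy)phenyl]ethyl}-9-borabicyclo[3.3.1]nonane | C(Cc1ccc(OC2CCCCO2)cc1)B1C2CCCC1CCC2
F3 | step 4 | 2,2-dimethyl-7-(3-methylbut-2-enyloxy)-5-{2-[4-(tetrahydro-2H-pyran-2-yloxy)phenyl]ethyl}chroman-4-one | CC(C)=CCOc1cc(CCc2ccc(OC3CCCCO3)cc2)c2c(c1)OC(C)(C)CC2=O
F4 | step 4 | 2,2-dimethyl-7-(3-methylbut-2-enyloxy)-5-{2-[4-(tetrahydro-2H-pyran-2-yloxy)phenyl]ethyl}chroman-4-ol | CC(C)=CCOc1cc(CCc2ccc(OC3CCCCO3)cc2)c2c(c1)OC(C)(C)CC2O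
F5 | step 4 | 2,2-dimethyl-7-(3-methylbut-2-enyloxy)-5-{2-[4-(tetrahydro-2H-pyran-2-yloxy)phenyl]ethyl}chroman-4-yl methanesulfonate | CC(C)=CCOc1cc(CCc2ccc(OC3CCCCO3)cc2)c2c(c1)OC(C)(C)CC2OS(C)(=O)=O
F6 | step 7 | 2-[2,2-dimethyl-7-(3-methylbut-2-enyloxy)-2H-chromen-5-yl]-1-[4-(tetrahydro-2H-pyran-2-yloxy)phenyl]ethanol | CC(C)=CCOc1cc(CC(O)c2ccc(OC3CCCCO3)cc2)c2c(c1)OC(C)(C)C=C2
F7 | step 7 | O-{2-[2,2-dimethyl-7-(3-methylbut-2-enyloxy)-2H-chromen-5-yl]-1-[4-(tetrahydro-2H-pyran-2-yloxy)phenyl]ethyl} S-methyl dithiocarbonate | CC(C)=CCOc1cc(CC(OC(=S)SC)c2ccc(OC3CCCCO3)cc2)c2c(c1)OC(C)(C)C=C2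
F8 | step 6 | 2,2-dimethyl-7-(3-methylbut-2-enyloxy)-5-{2-(4,4,5,5-tetramethyl-1,3,2-dioxaborolan-2-yl)-2-[4-(tetrahydro-2H-pyran-2-yloxy)phenyl]ethyl}-2H-chromen-4-yl trifluoromethanesulfonate | CC(C)=CCOc1cc(CC(B2OC(C)(C)C(C)(C)O2)c2ccc(OC3CCCCO3)cc2)c2c(c1)OC(C)(C)C=C2OS(=O)(=O)C(F)(F)F
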